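The plan rests on cutting the C4–C5 bond of ring A. C5 is both the α-carbon of the C6 carbonyl (the later carbinol) and the bearer of C4, the ring carbon of the exocyclic C4=C15 methylene; this is the pattern left when a C5=C6 silyl enol ether of ring B adds to a terminal alkyne tethered from C10. One gold-catalysed 6-exo-dig cyclisation closes ring A, sets C5 (cis fusion), and delivers the methylene and the C6 ketone together. The precursor is a carvone-derived cyclohexene: triisopropylsilyl enol ether at C5=C6, isopropyl at C7, silyl-protected hydroxyl at C9, and a quaternary C10 carrying the methyl and a pent-4-ynyl chain.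

Key step: step 8

Remark: eudesmane numbering is used (ring A = C1–C5 + C10, ring B = C5–C10, C14 = methyl on C10, C15 = methylene carbon on C4, β = the face of C14); the silylated chloroalkyne of step 5 is taken as a purchased building block.

Step 1
Reactants: 1 (R)-(−)-carvone [(5R)-2-methyl-5-(prop-1-en-2-yl)cyclohex-2-en-1-one]
Product: 2 (R)-carvotanacetone [(5R)-2-methyl-5-(propan-2-yl)cyclohex-2-en-1-one]
Conditions: H2 (1 atm), RhCl(PPh3)3 (cat.), toluene, rt
Reagents that add atoms: none
Why: Homogeneous hydrogenation with RhCl(PPh3)3 should saturate only the unhindered 1,1-disubstituted isopropenyl alkene and leave the trisubstituted conjugated alkene and the existing stereocentre (the later C7) untouched.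

Step 2
Reactants: 2 (R)-carvotanacetone
Product: 3 (1R,5R)-2-methyl-5-(propan-2-yl)cyclohex-2-en-1-ol (hydroxyl cis to isopropyl)
Conditions: NaBH4, CeCl3·7H2O, MeOH, −78 to 0 °C
Reagents that add atoms: none
Why: Luche 1,2-reduction, in which hydride should add axially to the half-chair that holds the isopropyl group equatorial, giving the equatorial alcohol cis to the isopropyl group and so fixing the later C9 relative to C7.

Step 3
Reactants: 3 (1R,5R)-2-methyl-5-(propan-2-yl)cyclohex-2-en-1-ol
Product: 4 tert-butyl(dimethyl){[(1R,5R)-2-methyl-5-(propan-2-yl)cyclohex-2-en-1-yl]oxy}silane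
Conditions: TBSCl, imidazole, DMF, rt
Reagents that add atoms: tert-butyl(chloro)dimethylsilane, CC(C)(C)[Si](C)(C)Cl
Why: Imidazole-promoted silylation of a secondary allylic alcohol touches no stereocentre and installs the bulky ether that later steers the conjugate addition.

Step 4
Reactants: 4 silyl ether of the cis alcohol
Product: 5 (4R,6R)-4-[(tert-butyldimethylsilyl)oxy]-3-methyl-6-(propan-2-yl)cyclohex-2-en-1-one (carbonyl carbon = later C6; silyloxy carbon = later C9)
Conditions: CrO3, 3,5-dimethylpyrazole, CH2Cl2, −20 °C
Reagents that add atoms: chromium trioxide, O=[Cr](=O)=O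
Why: Allylic C–H oxidation with the CrO3–dimethylpyrazole complex should convert the only allylic ring methylene into the enone carbonyl, as is known for cyclohexenyl silyl ethers, while the shielded tertiary allylic C–H under the silyl ether and the vinylic methyl are less reactive and no stereocentre changes.

Step 5
Reactants: 5 silyloxy enone; 6 (5-chloropent-1-yn-1-yl)trimethylsilane
Product: 8 (3R,4R,6R)-4-[(tert-butyldimethylsilyl)oxy]-3-methyl-6-(propan-2-yl)-1-[(trimethylsilyl)oxy]-3-[5-(trimethylsilyl)pent-4-yn-1-yl]cyclohex-1-ene (chain α; C14 β), via pentynyl Grignard reagent 7 (not isolated)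
Conditions: 6, Mg, THF, 65 °C; then 5, CuBr·SMe2 (10 mol %), TMSCl, HMPA, THF, −78 °C; Et3N
Reagents that add atoms: chlorotrimethylsilane, C[Si](C)(C)Cl
Why: Copper-catalysed, TMSCl-accelerated conjugate addition of the primary alkyl Grignard reagent should build the quaternary C10 and trap the enolate regiospecifically as the C5=C6 silyl enol ether, the alkyl group entering anti to the adjacent C9 silyloxy group (steric shielding plus the usual preference of 4-silyloxycyclohexenones for attack antiperiplanar to the C–O bond), so that the chain is α and C14 stays β, cis to the silyloxy group.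

Step 6
Reactants: 8 trimethylsilyl enol ether
Product: 10 (3R,4R,6R)-4-[(tert-butyldimethylsilyl)oxy]-3-methyl-6-(propan-2-yl)-1-[(triisopropylsilyl)oxy]-3-[5-(trimethylsilyl)pent-4-yn-1-yl]cyclohex-1-ene, via lithium enolate 9 (not isolated)
Conditions: MeLi, THF, 0 °C; then TIPSOTf, −78 °C to rt
Reagents that add atoms: triisopropylsilyl trifluoromethanesulfonate, CC(C)[Si](C(C)C)(C(C)C)OS(=O)(=O)C(F)(F)F
Why: Methyllithium cleaves the O–SiMe3 bond to the regiodefined lithium enolate without equilibration and the silyl triflate silylates it on oxygen (enolate transsilylation), exchanging the labile trimethylsilyl group for a triisopropylsilyl group that survives methanolic base and the protic gold conditions.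

Step 7
Reactants: 10 triisopropylsilyl enol ether with silylated alkyne
Product: 11 (3R,4R,6R)-4-[(tert-butyldimethylsilyl)oxy]-3-methyl-3-(pent-4-yn-1-yl)-6-(propan-2-yl)-1-[(triisopropylsilyl)oxy]cyclohex-1-ene (cyclisation precursor)
Conditions: K2CO3, MeOH/THF, rt
Reagents that add atoms: none
Why: Base-catalysed methanolysis of the alkynyl C–Si bond frees the terminal alkyne, while the triisopropylsilyl enol ether and the secondary silyl ether are stable to methanolic carbonate.

Step 8
Reactants: 11 cyclisation precursor
Product: 12 (5S,7R,9R,10R)-9-[(tert-butyldimethylsilyl)oxy]-5βH-eudesm-4(15)-en-6-one (cis-fused decalin; 7β-isopropyl; 9β-silyloxy; 10β-methyl)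
Conditions: Ph3PAuCl (10 mol %), AgBF4 (10 mol %), CH2Cl2/MeOH (10:1), 40 °C
Reagents that add atoms: none
Why: Ph3PAu+ (cationic monovalent gold from Ph3PAuCl and AgBF4) π-activates the terminal alkyne, C5 of the silyl enol ether adds to the internal carbon C4 anti to gold, the silyloxycarbenium ion gives up its silyl group to methanol to leave the C6 ketone, and protodeauration of the vinylgold species releases the C4=C15 methylene. The closest known reaction type is the gold-catalysed Conia-ene-type carbocyclisation of silyl enol ethers onto tethered terminal alkynes, which is established for exo closures of five- and six-membered rings. Ring A (C4, C3, C2, C1, C10, C5) closes in the 6-exo-dig mode; the 7-endo alternative would need attack at the unsubstituted terminus C15 and a larger ring. The new stereocentre C5 is controlled by C10: the tether leaves C10 on the α face as the equatorial substituent, so the alkyne can only reach the α lobe of C5, which is the axial direction of a chair-like ring B and anti to the axial C14 methyl, giving H5 β and a cis ring fusion (a trans fusion would require equatorial attack through a twist-boat). The step needs exo regiochemistry, an unconjugated exocyclic alkene and an intact C7 centre; the three-carbon tether, protodeauration under neutral conditions without base, and the triisopropylsilyl group (which slows simple methanolysis of the enol ether) should secure them.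

Step 9
Reactants: 12 silyloxy ketone
Product: 13 (5S,7R,9R,10R)-9β-hydroxy-5βH-eudesm-4(15)-en-6-one
Conditions: HF·pyridine, pyridine, THF, 0 °C to rt
Reagents that add atoms: none
Why: Fluoride-driven cleavage of the secondary silyl ether under buffered, non-basic conditions should free the 9-hydroxyl without epimerising C5 or C7 or moving the β,γ-alkene into conjugation.

Step 10
Reactants: 13 hydroxy ketone; 14 4-methoxybenzoyl chloride
Product: 15 (5S,7R,9R,10R)-6-oxo-5βH-eudesm-4(15)-en-9β-yl 4-methoxybenzoate
Conditions: 14, pyridine, DMAP (cat.), CH2Cl2, 0 °C to rt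
Reagents that add atoms: 4-methoxybenzoyl chloride (14), COc1ccc(cc1)C(Cl)=O
Why: DMAP-catalysed acylation (nucleophilic catalysis) of the equatorial 9-hydroxyl keeps the C9 configuration because the C–O bond is not broken, and the weak amine bases at room temperature should not enolise the ketone.

Step 11
Reactants: 15 keto ester
Product: 16 (5S,6S,7R,9R,10R)-6β-hydroxy-5βH-eudesm-4(15)-en-9β-yl 4-methoxybenzoate (target, CNP0107029.1)
Conditions: LiBH(s-Bu)3, THF, −78 °C; H2O
Reagents that add atoms: none
Why: Diastereoselective hydride reduction, in which the axial C14 methyl of the ring B chair is 1,3-diaxial to the axial (β) approach at C6, so the bulky borohydride should deliver hydride along the equatorial trajectory on the α face and give the axial 6β alcohol (the pattern of 3,3,5-trimethylcyclohexanone), while the aryl ester is not reduced at −78 °C.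

Compound list
1 | (R)-(−)-carvone, (5R)-2-methyl-5-(prop-1-en-2-yl)cyclohex-2-en-1-one | CC1=CC[C@@H](C(C)=C)CC1=O | starting material
2 | (R)-carvotanacetone, (5R)-2-methyl-5-(propan-2-yl)cyclohex-2-en-1-one | CC1=CC[C@@H](C(C)C)CC1=O | intermediate
3 | (1R,5R)-2-methyl-5-(propan-2-yl)cyclohex-2-en-1-ol (cis) | CC1=CC[C@@H](C(C)C)C[C@H]1O | intermediate
4 | tert-butyl(dimethyl){[(1R,5R)-2-methyl-5-(propan-2-yl)cyclohex-2-en-1-yl]oxy}silane | CC1=CC[C@@H](C(C)C)C[C@H]1O[Si](C)(C)C(C)(C)C | intermediate
5 | (4R,6R)-4-[(tert-butyldimethylsilyl)oxy]-3-methyl-6-(propan-2-yl)cyclohex-2-en-1-one | CC1=CC(=O)[C@@H](C(C)C)C[C@H]1O[Si](C)(C)C(C)(C)C | intermediate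
6 | (5-chloropent-1-yn-1-yl)trimethylsilane | C[Si](C)(C)C#CCCCCl | starting material
7 | [5-(trimethylsilyl)pent-4-yn-1-yl]magnesium chloride (not isolated) | C[Si](C)(C)C#CCCC[Mg]Cl | intermediate
8 | (3R,4R,6R)-4-[(tert-butyldimethylsilyl)oxy]-3-methyl-6-(propan-2-yl)-1-[(trimethylsilyl)oxy]-3-[5-(trimethylsilyl)pent-4-yn-1-yl]cyclohex-1-ene | C[Si](C)(C)C#CCCC[C@]1(C)C=C(O[Si](C)(C)C)[C@@H](C(C)C)C[C@H]1O[Si](C)(C)C(C)(C)C | intermediate
9 | lithium enolate corresponding to 8 (O–Li in place of O–SiMe3; not isolated) | C[Si](C)(C)C#CCCC[C@]1(C)C=C(O[Li])[C@@H](C(C)C)C[C@H]1O[Si](C)(C)C(C)(C)C | intermediate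
10 | (3R,4R,6R)-4-[(tert-butyldimethylsilyl)oxy]-3-methyl-6-(propan-2-yl)-1-[(triisopropylsilyl)oxy]-3-[5-(trimethylsilyl)pent-4-yn-1-yl]cyclohex-1-ene | C[Si](C)(C)C#CCCC[C@]1(C)C=C(O[Si](C(C)C)(C(C)C)C(C)C)[C@@H](C(C)C)C[C@H]1O[Si](C)(C)C(C)(C)C | intermediate
11 | (3R,4R,6R)-4-[(tert-butyldimethylsilyl)oxy]-3-methyl-3-(pent-4-yn-1-yl)-6-(propan-2-yl)-1-[(triisopropylsilyl)oxy]cyclohex-1-ene | C#CCCC[C@]1(C)C=C(O[Si](C(C)C)(C(C)C)C(C)C)[C@@H](C(C)C)C[C@H]1O[Si](C)(C)C(C)(C)C | intermediate
12 | (5S,7R,9R,10R)-9-[(tert-butyldimethylsilyl)oxy]-5βH-eudesm-4(15)-en-6-one (cis-fused) | C=C1CCC[C@]2(C)[C@H]1C(=O)[C@@H](C(C)C)C[C@H]2O[Si](C)(C)C(C)(C)C | intermediate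
13 | (5S,7R,9R,10R)-9β-hydroxy-5βH-eudesm-4(15)-en-6-one | C=C1CCC[C@]2(C)[C@H]1C(=O)[C@@H](C(C)C)C[C@H]2O | intermediate
14 | 4-methoxybenzoyl chloride | COc1ccc(cc1)C(Cl)=O | starting material
15 | (5S,7R,9R,10R)-6-oxo-5βH-eudesm-4(15)-en-9β-yl 4-methoxybenzoate | C=C1CCC[C@]2(C)[C@H]1C(=O)[C@@H](C(C)C)C[C@H]2OC(=O)c1ccc(OC)cc1 | intermediate
16 | (5S,6S,7R,9R,10R)-6β-hydroxy-5βH-eudesm-4(15)-en-9β-yl 4-methoxybenzoate | C=C1CCC[C@]2(C)[C@H]1[C@@H](O)[C@@H](C(C)C)C[C@H]2OC(=O)c1ccc(OC)cc1 | target

Total step count: 11
Longest linear sequence: 11 steps (1 to 16); 6 and 14 are used as purchased.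

Steps most likely to fail

Step 8. The 6-exo-dig closure may be slower than methanolysis of the enol ether or gold-promoted addition of methanol to the alkyne, so that uncyclised ketone or a methyl ketone accumulates. The fallback replaces π-acid catalysis by radical chemistry. Setting out from 11, N-iodosuccinimide in THF at −78 °C should give the regiodefined 2-iodocyclohexanone F1 (iodine on the later C5). Atom-transfer radical cyclisation of F1 [(Bu3Sn)2 (cat.), hν, benzene] should close ring A in the 6-exo-dig mode through the C5 α-keto radical and give the 15-iodo ketone F2. Bu3SnH with AIBN then removes the iodine, and the sequence rejoins the route at 12.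

Step 11. Facial selectivity may be poor or inverted: the C15 methylene group of ring A lies beneath C6 on the α face of the cis-fused system and can obstruct the equatorial trajectory. Hydride would then add from the β face, or the ketone would merely be enolised, and the C6 epimer would result. The fallback inverts C6 instead of relying on facial control. Setting out from 15, NaBH4 with CeCl3·7H2O in MeOH (small hydride, axial β delivery) should give the 6α-alcohol F3. A Mitsunobu reaction with chloroacetic acid (PPh3, DIAD, toluene) should invert C6 to the 6β-chloroacetate F4. Thiourea and NaHCO3 in EtOH cleave the chloroacetate beside the 4-methoxybenzoate, and the sequence comes back at 16.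

Step 5. Transfer of the functionalised primary alkyl group to the β,β-disubstituted carbon may be slow, with 1,2-addition or enolisation competing. Facial control may also be eroded, because the cis-7-isopropyl group disfavours the half-chair with an axial silyloxy group.

Further compounds
F1 | step 8 | 4-[(tert-butyldimethylsilyl)oxy]-2-iodo-3-methyl-3-(pent-4-yn-1-yl)-6-(propan-2-yl)cyclohexan-1-one (C2 epimers; other centres as in 11) | C#CCCC[C@]1(C)C(I)C(=O)[C@@H](C(C)C)C[C@H]1O[Si](C)(C)C(C)(C)C
F2 | step 8 | 9β-[(tert-butyldimethylsilyl)oxy]-15-iodo-5βH-eudesm-4(15)-en-6-one (alkene isomers; ring centres as in 12) | IC=C1CCC[C@]2(C)[C@H]1C(=O)[C@@H](C(C)C)C[C@H]2O[Si](C)(C)C(C)(C)C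
F3 | step 11 | 6α-hydroxy-5βH-eudesm-4(15)-en-9β-yl 4-methoxybenzoate (C6 epimer of 16) | C=C1CCC[C@]2(C)[C@H]1[C@H](O)[C@@H](C(C)C)C[C@H]2OC(=O)c1ccc(OC)cc1
F4 | step 11 | 6β-(chloroacetoxy)-5βH-eudesm-4(15)-en-9β-yl 4-methoxybenzoate | C=C1CCC[C@]2(C)[C@H]1[C@@H](OC(=O)CCl)[C@@H](C(C)C)C[C@H]2OC(=O)c1ccc(OC)cc1
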